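**Plan**

1. The target is read as (+)-catechin-(4α→8)-(+)-gallocatechin-(4β→8)-(+)-catechin: the top unit is 2,3-trans-3,4-trans and the middle unit is 2,3-trans-3,4-cis. Retrosynthetic cuts, in order: fifteen O-benzyl groups; top C3–O back to C3–B; O1–C2 and C3–C4 of the top pyran ring (ring C) in one retro-[4+2]; C4(top)–C8(middle); C4(middle)–C8(bottom).
2. Enabling feature: in the top unit O1–C8a–C4a–C4 is a latent 1-oxadiene. C4 is a diarylmethine held between the 5,7-dioxygenated ring A (O1 ortho to it) and the phloroglucinol-type ring D of the middle unit, so an o-hydroxybenzhydrol should lose water easily to a stabilised ortho-quinone methide. C2=C3 is a styrene of the catechol ring B.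
3. Helper: an oxygen on C3 would reverse the polarity of that styrene. A pinacol boronate stands in for it and is oxidised with retention afterwards.
4. Forward order: the pyran rings of the bottom and middle units arrive intact from (+)-catechin and (+)-gallocatechin. They are joined through a temporary glutarate tether (a 14-membered helper ring, cut later). The 8-bromine of the middle unit becomes an aryllithium that picks up ring A as a salicylaldehyde. The top pyran ring closes last.
5. Stereochemistry: C2/C3 of the two lower units come from the chiral pool. C4(middle) is set β by tether delivery on the face of 3-O. Top C2/C3 are trans from the E-alkene, top C4 follows from the endo rule, and the absolute sense of the three top centres comes from a chiral Brønsted acid.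

Key step: step 13

Remark: the C4 ether of the middle-unit electrophile is drawn 4β and the benzhydrol carbinol carbon is drawn without descriptor (both epimers). Neither configuration matters, because both carbons are ionised later.
Remark: the catalyst is used as the enantiomer that delivers the drawn configuration. The sense of induction has to be established by experiment, and both enantiomers are equally available.

**Step 1**
Reactants: 1 (+)-catechin
Product: 2 5,7,3',4'-tetra-O-benzyl-(+)-catechin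
Conditions: BnBr (4.4 equiv), K2CO3, DMF, 0 °C to rt, argon
Reagents that add atoms: benzyl bromide, BrCc1ccccc1
Why: Williamson etherification in which K2CO3 deprotonates only the four phenols, so the secondary 3-OH stays free and C2 and C3 are untouched.

**Step 2**
Reactants: 2 5,7,3',4'-tetra-O-benzyl-(+)-catechin
Product: 3 tetra-O-benzylcatechin 3-O-(hydrogen glutarate)
Conditions: glutaric anhydride (1.5 equiv), DMAP (0.2 equiv), pyridine, 50 °C
Reagents that add atoms: glutaric anhydride, O=C1CCCC(=O)O1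
Why: DMAP-catalysed acylation of the only free hydroxyl by a cyclic anhydride should stop at the half ester, which carries the free acid end of the tether.

**Step 3**
Reactants: 4 (+)-gallocatechin
Product: 5 5,7,3',4',5'-penta-O-benzyl-(+)-gallocatechin
Conditions: BnBr (5.5 equiv), K2CO3, DMF, 0 °C to rt, argon
Reagents that add atoms: benzyl bromide, BrCc1ccccc1
Why: Williamson etherification as in step 1, run under argon because the pyrogallol ring is air-sensitive in base, with the 3-OH left free and C2 and C3 untouched.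

**Step 4**
Reactants: 5 5,7,3',4',5'-penta-O-benzyl-(+)-gallocatechin
Product: 6 4β-(2-ethoxyethoxy)-5,7,3',4',5'-penta-O-benzylgallocatechin
Conditions: DDQ (1.5 equiv), 2-ethoxyethanol, CH2Cl2, rt
Reagents that add atoms: 2-ethoxyethanol, CCOCCO
Why: DDQ benzylic oxidation, in which hydride abstraction from C4 (the benzylic carbon conjugated with the 5,7-dioxygenated ring) gives a flavan-4-yl cation that the alcohol traps, presumably trans to the C2 aryl group, at a centre that step 7 erases.

**Step 5**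
Reactants: 6 4β-(2-ethoxyethoxy)-5,7,3',4',5'-penta-O-benzylgallocatechin
Product: 7 8-bromo-4β-(2-ethoxyethoxy)-5,7,3',4',5'-penta-O-benzylgallocatechin
Conditions: NBS (1.0 equiv), CH2Cl2, −78 °C to 0 °C
Reagents that add atoms: N-bromosuccinimide, O=C1CCC(=O)N1Br
Why: Electrophilic aromatic bromination goes to C8, the most nucleophilic ring carbon of 5,7-di-O-benzylflavans, and the bromine both blocks self-condensation in step 7 and serves as the handle for step 12.

**Step 6**
Reactants: 3 tetra-O-benzylcatechin 3-O-(hydrogen glutarate); 7 8-bromo-4β-(2-ethoxyethoxy)-5,7,3',4',5'-penta-O-benzylgallocatechin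
Product: 8 open glutarate diester joining 3-O of 7 to 3-O of the catechin unit
Conditions: DCC (1.2 equiv), DMAP (0.2 equiv), CH2Cl2, 0 °C to rt
Reagents that add atoms: none
Why: Steglich esterification joins the acid and the hindered secondary alcohol under neutral conditions that spare the acid-labile C4 ether.

**Step 7**
Reactants: 8 open glutarate diester
Product: 9 glutarate-bridged 8-bromo-penta-O-benzylgallocatechin-(4β→8)-tetra-O-benzylcatechin (14-membered helper ring)
Conditions: Me3SiOTf (0.2 equiv), CH2Cl2 (1 mM), −78 °C to −40 °C; Et3N quench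
Reagents that add atoms: none
Why: Lewis acid-promoted intramolecular Friedel–Crafts alkylation of the flavan-4-yl cation by C8 of the catechin unit, a reaction type known for diester-tethered catechin pairs, in which the short tether that starts from the β-oriented 3-O should allow delivery only to the β face and so set C4 as 3,4-cis (4β), while high dilution and the 8-bromine suppress oligomerisation.

**Step 8**
Reactants: 9 glutarate-bridged dimer
Product: 10 8-bromo-5,7,3',4',5'-penta-O-benzylgallocatechin-(4β→8)-5,7,3',4'-tetra-O-benzylcatechin (both 3-OH free)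
Conditions: NaOMe (0.3 equiv), MeOH–THF 1:1, 40 °C
Reagents that add atoms: none
Why: Base-catalysed transesterification (Zemplén type) cuts both ester bonds of the helper ring and touches neither the benzyl ethers, the aryl bromide nor any stereocentre.

**Step 9**
Reactants: 10 dimer diol
Product: 11 8-bromo-undeca-O-benzyl-gallocatechin-(4β→8)-catechin
Conditions: NaH (3 equiv), BnBr (3 equiv), n-Bu4NI (cat.), DMF, 0 °C to rt
Reagents that add atoms: benzyl bromide, BrCc1ccccc1
Why: Williamson etherification of the two secondary alkoxides masks the only acidic protons before the organolithium step with groups that leave in the final hydrogenolysis.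

**Step 10**
Reactants: 12 2,4,6-trihydroxybenzaldehyde
Product: 13 2,4-bis(benzyloxy)-6-hydroxybenzaldehyde
Conditions: BnBr (2.05 equiv), K2CO3 (2.2 equiv), DMF, rt
Reagents that add atoms: benzyl bromide, BrCc1ccccc1
Why: Selective Williamson etherification, since after two alkylations the remaining ortho hydroxyl is locked in a hydrogen bond to the formyl oxygen and should stay free.

**Step 11**
Reactants: 14 3,4-bis(benzyloxy)benzaldehyde; 15 bis[(pinacolato)boryl]methane
Product: 17 (E)-2-[3,4-bis(benzyloxy)styryl]-4,4,5,5-tetramethyl-1,3,2-dioxaborolane, via lithiated diborylmethane 16 (not isolated)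
Conditions: 15 (1.2 equiv), lithium 2,2,6,6-tetramethylpiperidide (1.2 equiv), THF, 0 °C; then 14, −78 °C to rt
Reagents that add atoms: none
Why: Boron–Wittig olefination, in which the α-boryl carbanion adds to the aldehyde and syn B–O elimination from the less crowded adduct should give the E-alkenylboronate.

**Step 12**
Reactants: 11 8-bromo-undeca-O-benzyl dimer; 13 2,4-bis(benzyloxy)-6-hydroxybenzaldehyde
Product: 20 o-hydroxybenzhydrol [2-hydroxy-4,6-bis(benzyloxy)phenyl](dimer-8-yl)methanol (both carbinol epimers), via sodium phenolate 18 (not isolated), via aryllithium 19 (not isolated)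
Conditions: 13, NaH (1.05 equiv), THF, 0 °C; separately 11, n-BuLi (1.05 equiv), THF, −78 °C; combine at −78 °C, warm to −20 °C; aq NaHCO3; used without chromatography on acidic silica
Reagents that add atoms: none
Why: Bromine–lithium exchange at C8 (flanked by two oxygens) followed by 1,2-addition of the aryllithium to the aldehyde, whose phenol is masked in the flask as its phenolate, gives a carbinol centre as a mixture that the next step erases.

**Step 13**
Reactants: 20 o-hydroxybenzhydrol; 17 (E)-styrylboronate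
Product: 22 3-deoxy-3β-(pinacolboryl) trimer (top unit 2α-aryl, 3β-boryl, 4α-aryl; 5,7,3',4'-tetra-O-benzyl), via ortho-quinone methide 21 (not isolated)
Conditions: 17 (2 equiv), N-triflylphosphoramide of 3,3'-bis(2,4,6-triisopropylphenyl)-BINOL (10 mol %, as the single enantiomer that gives 22), 5 Å molecular sieves, toluene–CH2Cl2, −40 °C to 0 °C
Reagents that add atoms: none
Why: Proposed new method: the chiral Brønsted acid dehydrates 20 to the ortho-quinone methide 21, whose 1-oxadiene O1=C8a–C4a=C4 stays hydrogen-bonded or ion-paired to the phosphoramide anion, and the electrophilic C4 terminus then bonds to the boron-bearing carbon of 17 while O1 closes on the benzylic carbon in a concerted but asynchronous inverse-electron-demand oxa-[4+2] cycloaddition, the charge building at C2 being carried by the 3,4-dibenzyloxyphenyl ring and by σ(C–B) hyperconjugation. The closest known reaction type is the chiral N-triflylphosphoramide-catalysed [4+2] cycloaddition of ortho-quinone methides from o-hydroxybenzhydrols with styrenes, which gives 2,4-cis-diarylchromans, whereas an alkenylboronate as the two-carbon partner has not been shown. The only ring closed is the top pyran ring, by an intermolecular [4+2] closure that makes C3–C4 and O1–C2 in one event. C2 and C3 should come out trans because the E geometry of 17 is transferred suprafacially, C4 should come out cis to the C2 aryl and trans to boron because only E-configured 21 (ring D in the outside position) can reach the transition state and the ring B aryl sits endo under ring A, and the absolute sense of all three centres is set by the catalyst pocket that covers one face of 21, the resident stereocentres being remote. The step needs C3-to-C4 regiochemistry, which an oxygen on C3 would reverse and which boron (no lone pair, β-cation stabilising) leaves under the control of ring B, and it needs a single oxadiene, which is secured because the 8a-OH is the only free phenol of 20. Excess 17 and molecular sieves should suppress capture of 21 by a second molecule of 20 or by water.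

**Step 14**
Reactants: 22 3β-boryl trimer
Product: 23 pentadeca-O-benzyl trimer with free top 3-OH
Conditions: 30% aq H2O2, 2 M aq NaOH, THF, 0 °C
Reagents that add atoms: hydrogen peroxide, OO
Why: Oxidation of a secondary alkylboronic ester by hydroperoxide proceeds through a 1,2-metallate shift with retention, so the β-oriented C3–B bond becomes the β-oriented C3–OH, and the low temperature should keep β-elimination of the O1 aryloxide in check.

**Step 15**
Reactants: 23 pentadeca-O-benzyl trimer
Product: 24 (+)-catechin-(4α→8)-(+)-gallocatechin-(4β→8)-(+)-catechin (target)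
Conditions: H2 (1 atm), Pd(OH)2/C, THF–MeOH–H2O, rt
Reagents that add atoms: none
Why: Catalytic hydrogenolysis of all fifteen benzyl ethers under neutral conditions, the standard last step for benzylated proanthocyanidins, should leave the interflavan bonds and all eight stereocentres intact.

**Compound list**

1 | (+)-catechin | Oc1cc(O)c2c(c1)O[C@H](c1ccc(O)c(O)c1)[C@@H](O)C2 | starting material
2 | 5,7,3',4'-tetra-O-benzyl-(+)-catechin | O(Cc9ccccc9)c1cc(OCc9ccccc9)c2c(c1)O[C@H](c1ccc(OCc9ccccc9)c(OCc9ccccc9)c1)[C@@H](O)C2 | intermediate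
3 | tetra-O-benzylcatechin 3-O-(hydrogen glutarate) | O(Cc9ccccc9)c1cc(OCc9ccccc9)c2c(c1)O[C@H](c1ccc(OCc9ccccc9)c(OCc9ccccc9)c1)[C@@H](OC(=O)CCCC(=O)O)C2 | intermediate
4 | (+)-gallocatechin | Oc1cc(O)c2c(c1)O[C@H](c1cc(O)c(O)c(O)c1)[C@@H](O)C2 | starting material
5 | 5,7,3',4',5'-penta-O-benzyl-(+)-gallocatechin | O(Cc9ccccc9)c1cc(OCc9ccccc9)c2c(c1)O[C@H](c1cc(OCc9ccccc9)c(OCc9ccccc9)c(OCc9ccccc9)c1)[C@@H](O)C2 | intermediate
6 | 4β-(2-ethoxyethoxy)-penta-O-benzylgallocatechin | O(Cc9ccccc9)c1cc(OCc9ccccc9)c2c(c1)O[C@H](c1cc(OCc9ccccc9)c(OCc9ccccc9)c(OCc9ccccc9)c1)[C@@H](O)[C@H]2OCCOCC | intermediate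
7 | 8-bromo-4β-(2-ethoxyethoxy)-penta-O-benzylgallocatechin | Brc1c(OCc9ccccc9)cc(OCc9ccccc9)c2c1O[C@H](c1cc(OCc9ccccc9)c(OCc9ccccc9)c(OCc9ccccc9)c1)[C@@H](O)[C@H]2OCCOCC | intermediate
8 | open glutarate diester (3-O of 7 to 3-O of 2) | Brc1c(OCc9ccccc9)cc(OCc9ccccc9)c2c1O[C@H](c1cc(OCc9ccccc9)c(OCc9ccccc9)c(OCc9ccccc9)c1)[C@@H](OC(=O)CCCC(=O)O[C@H]3Cc4c(OCc9ccccc9)cc(OCc9ccccc9)cc4O[C@@H]3c3ccc(OCc9ccccc9)c(OCc9ccccc9)c3)[C@H]2OCCOCC | intermediate
9 | glutarate-bridged 8-bromo-nona-O-benzyl-gallocatechin-(4β→8)-catechin | Brc1c(OCc9ccccc9)cc(OCc9ccccc9)c2c1O[C@H](c1cc(OCc9ccccc9)c(OCc9ccccc9)c(OCc9ccccc9)c1)[C@@H](OC(=O)CCCC(=O)O3)[C@H]2c1c(OCc9ccccc9)cc(OCc9ccccc9)c2c1O[C@H](c1ccc(OCc9ccccc9)c(OCc9ccccc9)c1)[C@@H]3C2 | intermediate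
10 | 8-bromo-nona-O-benzyl-gallocatechin-(4β→8)-catechin, both 3-OH free | Brc1c(OCc9ccccc9)cc(OCc9ccccc9)c2c1O[C@H](c1cc(OCc9ccccc9)c(OCc9ccccc9)c(OCc9ccccc9)c1)[C@@H](O)[C@H]2c1c(OCc9ccccc9)cc(OCc9ccccc9)c2c1O[C@H](c1ccc(OCc9ccccc9)c(OCc9ccccc9)c1)[C@@H](O)C2 | intermediate
11 | 8-bromo-undeca-O-benzyl-gallocatechin-(4β→8)-catechin | Brc1c(OCc9ccccc9)cc(OCc9ccccc9)c2c1O[C@H](c1cc(OCc9ccccc9)c(OCc9ccccc9)c(OCc9ccccc9)c1)[C@@H](OCc9ccccc9)[C@H]2c1c(OCc9ccccc9)cc(OCc9ccccc9)c2c1O[C@H](c1ccc(OCc9ccccc9)c(OCc9ccccc9)c1)[C@@H](OCc9ccccc9)C2 | intermediate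
12 | 2,4,6-trihydroxybenzaldehyde | O=Cc1c(O)cc(O)cc1O | starting material
13 | 2,4-bis(benzyloxy)-6-hydroxybenzaldehyde | O=Cc1c(O)cc(OCc9ccccc9)cc1OCc9ccccc9 | intermediate
14 | 3,4-bis(benzyloxy)benzaldehyde | O=Cc1ccc(OCc2ccccc2)c(OCc2ccccc2)c1 | starting material
15 | bis[(pinacolato)boryl]methane | CC1(C)OB(CB2OC(C)(C)C(C)(C)O2)OC1(C)C | starting material
16 | lithiated diborylmethane | [Li]C(B1OC(C)(C)C(C)(C)O1)B1OC(C)(C)C(C)(C)O1 | intermediate
17 | (E)-2-[3,4-bis(benzyloxy)styryl]-4,4,5,5-tetramethyl-1,3,2-dioxaborolane | CC1(C)OB(/C=C/c2ccc(OCc3ccccc3)c(OCc3ccccc3)c2)OC1(C)C | intermediate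
18 | sodium 3,5-bis(benzyloxy)-2-formylphenolate | [Na+].[O-]c1cc(OCc2ccccc2)cc(OCc2ccccc2)c1C=O | intermediate
19 | 8-lithio-undeca-O-benzyl-gallocatechin-(4β→8)-catechin | [Li]c1c(OCc9ccccc9)cc(OCc9ccccc9)c2c1O[C@H](c1cc(OCc9ccccc9)c(OCc9ccccc9)c(OCc9ccccc9)c1)[C@@H](OCc9ccccc9)[C@H]2c1c(OCc9ccccc9)cc(OCc9ccccc9)c2c1O[C@H](c1ccc(OCc9ccccc9)c(OCc9ccccc9)c1)[C@@H](OCc9ccccc9)C2 | intermediate
20 | o-hydroxybenzhydrol (carbinol carbon as both epimers) | Oc1cc(OCc9ccccc9)cc(OCc9ccccc9)c1C(O)c1c(OCc9ccccc9)cc(OCc9ccccc9)c2c1O[C@H](c1cc(OCc9ccccc9)c(OCc9ccccc9)c(OCc9ccccc9)c1)[C@@H](OCc9ccccc9)[C@H]2c1c(OCc9ccccc9)cc(OCc9ccccc9)c2c1O[C@H](c1ccc(OCc9ccccc9)c(OCc9ccccc9)c1)[C@@H](OCc9ccccc9)C2 | intermediate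
21 | (E)-ortho-quinone methide (ring D trans to the carbonyl carbon) | O=C1C=C(OCc9ccccc9)C=C(OCc9ccccc9)/C1=C\c1c(OCc9ccccc9)cc(OCc9ccccc9)c2c1O[C@H](c1cc(OCc9ccccc9)c(OCc9ccccc9)c(OCc9ccccc9)c1)[C@@H](OCc9ccccc9)[C@H]2c1c(OCc9ccccc9)cc(OCc9ccccc9)c2c1O[C@H](c1ccc(OCc9ccccc9)c(OCc9ccccc9)c1)[C@@H](OCc9ccccc9)C2 | intermediate
22 | 3β-(pinacolboryl) trimer, pentadeca-O-benzyl | O(Cc9ccccc9)c1cc(OCc9ccccc9)c2c(c1)O[C@H](c1ccc(OCc9ccccc9)c(OCc9ccccc9)c1)[C@@H](B1OC(C)(C)C(C)(C)O1)[C@@H]2c1c(OCc9ccccc9)cc(OCc9ccccc9)c2c1O[C@H](c1cc(OCc9ccccc9)c(OCc9ccccc9)c(OCc9ccccc9)c1)[C@@H](OCc9ccccc9)[C@H]2c1c(OCc9ccccc9)cc(OCc9ccccc9)c2c1O[C@H](c1ccc(OCc9ccccc9)c(OCc9ccccc9)c1)[C@@H](OCc9ccccc9)C2 | intermediate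
23 | pentadeca-O-benzyl trimer, top 3-OH free | O(Cc9ccccc9)c1cc(OCc9ccccc9)c2c(c1)O[C@H](c1ccc(OCc9ccccc9)c(OCc9ccccc9)c1)[C@@H](O)[C@@H]2c1c(OCc9ccccc9)cc(OCc9ccccc9)c2c1O[C@H](c1cc(OCc9ccccc9)c(OCc9ccccc9)c(OCc9ccccc9)c1)[C@@H](OCc9ccccc9)[C@H]2c1c(OCc9ccccc9)cc(OCc9ccccc9)c2c1O[C@H](c1ccc(OCc9ccccc9)c(OCc9ccccc9)c1)[C@@H](OCc9ccccc9)C2 | intermediate
24 | (+)-catechin-(4α→8)-(+)-gallocatechin-(4β→8)-(+)-catechin | Oc1cc(O)c2c(c1)O[C@H](c1ccc(O)c(O)c1)[C@@H](O)[C@@H]2c1c(O)cc(O)c2c1O[C@H](c1cc(O)c(O)c(O)c1)[C@@H](O)[C@H]2c1c(O)cc(O)c2c1O[C@H](c1ccc(O)c(O)c1)[C@@H](O)C2 | target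

**Totals**

Total step count: 15.
Longest linear sequence: 11 steps (3, 4, 5, 6, 7, 8, 9, 12, 13, 14, 15, from (+)-gallocatechin).

**Steps most likely to fail**

**Step 13.**
- What may go wrong:
  - The strongly stabilised, tetra-ortho-substituted quinone methide may react too slowly with a β-borylated styrene.
  - The developing C2 cation may shed boron, with ring opening to a 1,3-diarylpropene.
  - The catalyst may discriminate the two faces poorly.
- Fallback with known chemistry, same ring still closed last, from 11 back to 23: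
  - Compound 11 is lithiated (n-BuLi, THF, −78 °C) and formylated with DMF to the dimer 8-carbaldehyde F1.
  - Claisen–Schmidt condensation of F1 with commercial 3',4'-bis(benzyloxy)acetophenone (KOH, EtOH–THF) gives the E-enone F2.
  - A Brønsted acid-promoted conjugate Friedel–Crafts addition of commercial 3,5-bis(benzyloxy)phenol to F2, followed by cyclodehydration, closes the pyran ring as the 4-aryl-4H-chromene F3. The C4 epimers are separated at this stage.
  - Hydroboration (BH3·THF, 0 °C) should take place on the face away from the pseudo-axial C4 aryl group. This places hydrogen on C2 and boron on C3 trans to that aryl group, and H2O2/NaOH then leads to 23.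

**Step 7.**
- What may go wrong:
  - Macrocyclisation may lose to intermolecular coupling.
  - The 3-O-acyl carbonyl may participate at C4 and steer the arene to the α face.
  - The tether length may fit poorly.

**Step 12.**
- What may go wrong:
  - Addition of the hindered aryllithium to the phenolate-deactivated aldehyde may be sluggish.
  - The aryllithium may be protonated.
  - The very labile benzhydrol may ionise during work-up.
- Fallback from 13 (with 19) back to 21:
  - Compound 13 is converted with Boc2O (i-Pr2NEt, DMAP cat.) into the aryl tert-butyl carbonate F4, whose aldehyde is not deactivated.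
  - Addition of 19 at −78 °C is followed by migration of the Boc group from the phenol oxygen to the new alkoxide.
  - A cold AcOH quench gives the phenolic benzhydryl tert-butyl carbonate F5, which is not chromatographed.
  - Under the conditions of step 13, F5 should fragment directly to 21.

**Further compounds**

F1 | step 13 | undeca-O-benzyl-gallocatechin-(4β→8)-catechin 8-carbaldehyde | O=Cc1c(OCc9ccccc9)cc(OCc9ccccc9)c2c1O[C@H](c1cc(OCc9ccccc9)c(OCc9ccccc9)c(OCc9ccccc9)c1)[C@@H](OCc9ccccc9)[C@H]2c1c(OCc9ccccc9)cc(OCc9ccccc9)c2c1O[C@H](c1ccc(OCc9ccccc9)c(OCc9ccccc9)c1)[C@@H](OCc9ccccc9)C2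
F2 | step 13 | (E)-1-[3,4-bis(benzyloxy)phenyl]-3-(dimer-8-yl)prop-2-en-1-one | O=C(c1ccc(OCc9ccccc9)c(OCc9ccccc9)c1)/C=C/c1c(OCc9ccccc9)cc(OCc9ccccc9)c2c1O[C@H](c1cc(OCc9ccccc9)c(OCc9ccccc9)c(OCc9ccccc9)c1)[C@@H](OCc9ccccc9)[C@H]2c1c(OCc9ccccc9)cc(OCc9ccccc9)c2c1O[C@H](c1ccc(OCc9ccccc9)c(OCc9ccccc9)c1)[C@@H](OCc9ccccc9)C2
F3 | step 13 | 5,7-bis(benzyloxy)-2-[3,4-bis(benzyloxy)phenyl]-4α-(dimer-8-yl)-4H-chromene | O(Cc9ccccc9)c1cc(OCc9ccccc9)c2c(c1)OC(c1ccc(OCc9ccccc9)c(OCc9ccccc9)c1)=C[C@@H]2c1c(OCc9ccccc9)cc(OCc9ccccc9)c2c1O[C@H](c1cc(OCc9ccccc9)c(OCc9ccccc9)c(OCc9ccccc9)c1)[C@@H](OCc9ccccc9)[C@H]2c1c(OCc9ccccc9)cc(OCc9ccccc9)c2c1O[C@H](c1ccc(OCc9ccccc9)c(OCc9ccccc9)c1)[C@@H](OCc9ccccc9)C2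
F4 | step 12 | 3,5-bis(benzyloxy)-2-formylphenyl tert-butyl carbonate | O=Cc1c(OC(=O)OC(C)(C)C)cc(OCc9ccccc9)cc1OCc9ccccc9
F5 | step 12 | [2-hydroxy-4,6-bis(benzyloxy)phenyl](dimer-8-yl)methyl tert-butyl carbonate (both epimers) | Oc1cc(OCc9ccccc9)cc(OCc9ccccc9)c1C(OC(=O)OC(C)(C)C)c1c(OCc9ccccc9)cc(OCc9ccccc9)c2c1O[C@H](c1cc(OCc9ccccc9)c(OCc9ccccc9)c(OCc9ccccc9)c1)[C@@H](OCc9ccccc9)[C@H]2c1c(OCc9ccccc9)cc(OCc9ccccc9)c2c1O[C@H](c1ccc(OCc9ccccc9)c(OCc9ccccc9)c1)[C@@H](OCc9ccccc9)C2
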